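## Structural features

The target 38 is a germacranolide: a ten-membered carbocycle C1–C10 trans-fused along C7–C8 to an α-methylene-γ-butyrolactone (C11, C12, C13; lactone oxygen on C8). Seven contiguous stereocentres run from C4 to C10: the trisubstituted epoxide (C4 with its methyl, C5), the senecioate carbinol C6, the fusion carbons C7 and C8, the free carbinol C9 and the methyl-bearing C10. C1–C3 are plain methylenes. Read along the chain from C10 to C6, the relations are Me10/O9 anti, O9/O8 anti (an erythro diol), O8/C11 syn (the trans lactone) and C11/O6 syn. In the oxirane C3 and C6 are cis, the imprint of a (Z)-C4=C5 olefin, and the oxirane oxygen is threo to O6. The fragile groups are the exo-methylene lactone (Michael acceptor), the epoxide (acid, transannular attack by O9), the senecioate (deconjugation or cleavage by base) and the O6/O8/O9 hydroxy-lactone array, which can translactonise. The real difficulty is closing the ten-membered ring on a chain with five contiguous sp3 stereocentres (C6–C10), and then controlling the face of a late epoxidation in a medium ring. The key step exploits the C1–C3 methylene run: C3 is a primary allylic carbon on the (Z)-olefin and C2 is unsubstituted and can carry a removable phenylsulfonyl group, so the ring bond C2–C3 can be made by SN2 displacement with no stereocentre at stake.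

## Logic of the disconnections

**38 ⇒ 37 ⇒ 35 + 36.** The O9–benzyl bond and the O6–acyl bond are cut last. The ester cannot survive enolate or carbanion chemistry, and O9 must stay distinguishable from O6, so O9 keeps one benzyl-type ether from the moment C9 is made. The forward steps need an acylation that does not deconjugate 36 and a final deprotection that is neutral towards epoxide, ester and methylene lactone.

**35 ⇒ 34 ⇒ 33.** The two C–O bonds of the oxirane and the O6–Si bond are cut. The (Z)-olefin is what makes C3 allylic for the ring closure, so the epoxide has to follow it. This leaves the configuration of C4 and C5 as the only stereochemistry set on the macrocycle. The forward step must deliver oxygen to the face threo to O6.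

**33 ⇒ 30 ⇒ 29 ⇒ 28.** The C11=C13 bond is cut and C12 is taken back to the aldehyde level as a methyl acetal in a five-membered ring with O8. An enolisable lactone or an acrylate cannot pass the carbanion step. With the acetal, O8 is never free, so no choice between a γ- and a δ-lactone arises and O9 needs no second protection. The forward steps need acetal hydrolysis selective over a secondary silyl ether.

**28 ⇒ 27 ⇒ 26 (key).** The C2–S bond and the ring bond C2–C3 are cut, opening the carbocycle to a chain with a sulfone-stabilised carbanion at C2 and a primary (Z)-allylic chloride at C3. An 8,9-acetonide with a C12 silyl ether and a benzyl-type ether on O6 would also give a base-stable chain. It is not used because it releases O8 and O9 together and places an ether oxygen five atoms from the electrophilic C3. In 26 the only carbon acid is C2, O6 is a silyl ether, and the trans-fused oxolane holds C6 and C9 as they are held in 38. The forward step needs high dilution and SN2 rather than SN2′ attack.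

**26 ⇒ 24 ⇒ 23 ⇒ 22 ⇒ 17 + 21.** The C3–Cl bond goes back to C3–O and the C5–C6 bond is cut. This splits the chain into a stereo-rich aldehyde and a small alkenyl iodide of fixed (Z) geometry. The forward addition must follow the Felkin–Anh sense at C6, and the two allylic oxygens must be told apart (primary triethylsilyl against secondary tert-butyldimethylsilyl).

**21 ⇒ 20 ⇒ 18.** The C4–CH3 and C5–I bonds are cut across an alkyne. Anti carbometalation directed by the hydroxyl sets the (Z) geometry in one step from a three-carbon alkyne.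

**17 ⇒ 15 ⇒ 14 ⇒ 12 + 13.** The C6 aldehyde is traced to a 2-methylprop-1-enyl group, the sulfone to a sulfide, and the C2–S bond is cut. The trisubstituted olefin is a masked aldehyde that is inert to the sulfur chemistry, and the vinyl group left by the crotylation accepts 13 directly in the anti-Markovnikov sense. The forward steps need chemoselection between a terminal and a trisubstituted olefin.

**12 ⇒ 11 ⇒ 8 + 9.** The O9–benzyl and C9–C10 bonds are cut. One crotyl transfer sets C9 and C10 (anti) and leaves the C1=C2 vinyl group. The forward step needs reagent control of the aldehyde face (8,9-anti).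

**8 ⇒ 7 ⇒ 6 ⇒ 5 ⇒ 2 + 3; 2 ⇒ 1.** C9 and C12 are returned to the alcohol and lactone levels, and the C6–C7 bond is cut by a conjugate addition. C8 comes from the chiral pool and directs C7 (trans). The forward addition must occur anti to the C8 substituent.

## Other disconnections considered

**Alternative 1:** The cut is C3–C4. The open-chain iodide A1 (lactone in place, 6-OTES, 9-OTBS, an allyl terminus C1–C2=C3 on C10, a (Z)-C4 iodide) is hydroborated at its terminal olefin with 9-BBN and coupled intramolecularly (Pd(dppf)Cl2, Cs2CO3, high dilution) to give the lactone-fused (Z)-cyclodecene A2.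
- In its favour: the olefin geometry is carried with retention from the iodide, which is the equal of the chosen plan, where it is also fixed before ring closure.
- In its favour: A2 already holds the lactone and needs no auxiliary. The sulfone oxidation, the desulfonylation and the masking and unmasking of the lactone fall away. On step count this is the better plan, by about five steps, if the coupling works.
- Against: the ring must close by reductive elimination from an eleven-membered palladacycle with β-hydrogens on C2. B-alkyl couplings to medium rings are far less documented than to large rings, and β-hydride elimination, protodeboronation and dimerisation are the likely competitors.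
- Against: the lactone meets aqueous carbonate.
- Against: the (Z)-α-methyl alkenyl iodide next to the C6 carbinol is harder to make cleanly than 20.
- Comparison: the chosen plan closes the same ring by a metal-free SN2 step with direct precedent for ten-membered terpenoid rings, and pays for that safety with the sulfone steps.

**Alternative 2:** Here the ring is released, not closed. The C4–C9 bond of the cis-decalin A3 is broken: C9 tertiary alkoxide, angular C4 methyl, equatorial C5 mesylate anti-periplanar to C4–C9, C3 axial on the mesylate ring. Base gives the (Z)-cyclodecenone A4.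
- In its favour: no dilution is needed and entropy is not fought. As a ring-forming event it is better than any ten-membered cyclisation, including the chosen one.
- In its favour: the (Z) geometry follows from the decalin stereochemistry, and C6, C7 and C8 are all equatorial on a chair, so cyclic control there is at least the equal of the chosen acyclic control.
- Against: A3 needs three stereocentres (C4, C5, C9) that are built only to be destroyed, on a contiguously substituted ring, with a hindered mesylate between a quaternary carbon and C6.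
- Against: A4 has a C9 ketone flanked by the epimerisable C10, transannular to the olefin just formed (ene or aldol reclosure), and C9 must then be reduced stereoselectively on the medium ring.
- Against: the C7 vinyl group lacks the carboxyl carbon C12, so the lactone still needs a C–C bond.
- Comparison: more stereochemical work before and after the key step and a clearly longer route. The chosen plan sets C6–C10 once and keeps them.

**Alternative 3:** The C3–C8 bond is broken as C1–C10 forms. The potassium alkoxide of the trans-1-[(E)-propenyl]-2-vinylcyclohexanol A5 (epoxide, 6-OTBS and the C7 side chain already on the six-membered ring) rearranges and A6 is released as its C8 enolate and protonated.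
- In its favour: a [3,3] ring expansion with no dilution. C10 is set through a chair transition state, equal to the chosen plan in reliability.
- In its favour: the epoxide is set on a cyclohexene, where facial control is better than on the ten-membered ring of the chosen plan.
- In its favour: the path to the ten-membered ring is short.
- Against: A6 lacks O9, has C8 as a ketone and carries an extra (E)-C2=C3 olefin. It needs C9 hydroxylation (trapping of the regiodefined enolate is a partial remedy), a C8 reduction and the saturation of a vinyl epoxide without hydrogenolysis.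
- Against: in A5 an alkoxide sits next to an epoxide under strongly basic conditions.
- Comparison: three stereochemical operations would be left for the medium ring against one in the chosen plan, and step economy after the key step is worse.

Key step: step 17

Remark: locants C1–C13 are those of 38 and are kept for every intermediate; the acetal carbon C12 (6, 7, 8, 11, 12, 14–17, 22–29) and C2 of 27 are carried as epimer mixtures that converge at 30 and 28.

## Route

Step 1
Reactants: 1 (S)-5-(hydroxymethyl)furan-2(5H)-one
Product: 2 (S)-5-[(tert-butyldimethylsilyloxy)methyl]furan-2(5H)-one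
Conditions: TBSCl, imidazole, CH2Cl2, 0 °C to rt
Reagents that add atoms: tert-butyldimethylsilyl chloride, CC(C)(C)[Si](C)(C)Cl
Why: O-silylation of a primary alcohol; imidazole is too weak a base to epimerise the γ-centre, so C8 is taken unchanged from the chiral pool.

Step 2
Reactants: 2 (S)-5-[(tert-butyldimethylsilyloxy)methyl]furan-2(5H)-one; 3 (2-methylprop-1-en-1-yl)magnesium bromide
Product: 5 (4R,5S)-5-[(tert-butyldimethylsilyloxy)methyl]-4-(2-methylprop-1-en-1-yl)dihydrofuran-2(3H)-one, via bromomagnesium bis(2-methylprop-1-enyl)cuprate 4 (not isolated)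
Conditions: 3 (2.4 equiv), CuI (1.2 equiv), THF, −40 °C; then 2, −78 °C; aq NH4Cl
Reagents that add atoms: none
Why: Cuprate conjugate addition to a butenolide; the silyloxymethyl group on C8 shields one face, so the alkenyl group enters anti and C7 is set trans (R). The alkenyl group is a masked C6 aldehyde.

Step 3
Reactants: 5 (4R,5S)-5-[(tert-butyldimethylsilyloxy)methyl]-4-(2-methylprop-1-en-1-yl)dihydrofuran-2(3H)-one
Product: 6 (4R,5S)-5-[(tert-butyldimethylsilyloxy)methyl]-4-(2-methylprop-1-en-1-yl)tetrahydrofuran-2-ol
Conditions: iBu2AlH (DIBAL-H, 1.1 equiv), CH2Cl2, −78 °C; Rochelle salt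
Reagents that add atoms: none
Why: Partial reduction of a γ-lactone; the tetrahedral aluminate is stable at −78 °C and gives the lactol on work-up.

Step 4
Reactants: 6 (4R,5S)-5-[(tert-butyldimethylsilyloxy)methyl]-4-(2-methylprop-1-en-1-yl)tetrahydrofuran-2-ol
Product: 7 [(2S,3R)-5-methoxy-3-(2-methylprop-1-en-1-yl)tetrahydrofuran-2-yl]methanol
Conditions: CSA (0.1 equiv), MeOH, 0 °C to rt
Reagents that add atoms: methanol, CO
Why: Fischer-type acetalisation of the lactol through the oxocarbenium ion; the same acid methanolysis cleaves the primary silyl ether. The anomeric mixture is of no consequence because C12 becomes a carbonyl again in step 20.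

Step 5
Reactants: 7 [(2S,3R)-5-methoxy-3-(2-methylprop-1-en-1-yl)tetrahydrofuran-2-yl]methanol
Product: 8 (2S,3R)-5-methoxy-3-(2-methylprop-1-en-1-yl)tetrahydrofuran-2-carbaldehyde
Conditions: Dess–Martin periodinane, NaHCO3, CH2Cl2, 0 °C to rt; used crude
Reagents that add atoms: none
Why: Buffered Dess–Martin oxidation of a primary alcohol; neutral conditions protect the acetal and the α-alkoxy centre C8, whose trans arrangement to C7 is also the thermodynamic one.

Step 6
Reactants: 8 (2S,3R)-5-methoxy-3-(2-methylprop-1-en-1-yl)tetrahydrofuran-2-carbaldehyde; 9 (E)-but-2-ene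
Product: 11 (1R,2R)-1-[(2S,3R)-5-methoxy-3-(2-methylprop-1-en-1-yl)tetrahydrofuran-2-yl]-2-methylbut-3-en-1-ol, via (E)-crotyl-bis(isopinocampheyl)borane 10 (not isolated)
Conditions: 9, KOtBu, n-BuLi, THF, −78 to −45 °C; (+)-Ipc2BOMe, −78 °C; BF3·OEt2; 8, −78 °C; then NaOH, H2O2, 0 °C to rt
Reagents that add atoms: none
Why: Brown crotylboration through a closed chair transition state; the (E)-crotyl geometry gives the 9,10-anti pair, and the reagent made from (+)-Ipc2BOMe ((−)-α-pinene series) attacks the Re face of the aldehyde to give 9R. That face is also the Felkin–Anh/Cornforth face of the α-alkoxy aldehyde (8,9-anti), so reagent and substrate are matched; a pinacol (E)-crotylboronate alone would rely on weak substrate bias.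

Step 7
Reactants: 11 (1R,2R)-1-[(2S,3R)-5-methoxy-3-(2-methylprop-1-en-1-yl)tetrahydrofuran-2-yl]-2-methylbut-3-en-1-ol
Product: 12 (2S,3R)-5-methoxy-2-[(1R,2R)-1-(4-methoxybenzyloxy)-2-methylbut-3-en-1-yl]-3-(2-methylprop-1-en-1-yl)tetrahydrofuran
Conditions: NaH, PMBCl, Bu4NI (cat.), DMF, 0 °C to rt
Reagents that add atoms: 4-methoxybenzyl chloride, COc1ccc(CCl)cc1
Why: Williamson etherification on a substrate with no base-sensitive group; O9 receives the one protecting group it keeps until the last step.

Step 8
Reactants: 12 (2S,3R)-5-methoxy-2-[(1R,2R)-1-(4-methoxybenzyloxy)-2-methylbut-3-en-1-yl]-3-(2-methylprop-1-en-1-yl)tetrahydrofuran; 13 benzenethiol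
Product: 14 (2S,3R)-5-methoxy-2-[(1R,2R)-1-(4-methoxybenzyloxy)-2-methyl-4-(phenylsulfanyl)butyl]-3-(2-methylprop-1-en-1-yl)tetrahydrofuran
Conditions: 13 (2 equiv), AIBN (0.1 equiv), toluene (degassed), 80 °C
Reagents that add atoms: none
Why: Radical thiol–ene addition; the thiyl radical adds at the terminal carbon C2 (anti-Markovnikov) and the secondary radical is quenched by the thiol far faster than it can cyclise. Addition to the trisubstituted olefin is reversible and sterically slow, and that olefin has no geometry to lose.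

Step 9
Reactants: 14 (2S,3R)-5-methoxy-2-[(1R,2R)-1-(4-methoxybenzyloxy)-2-methyl-4-(phenylsulfanyl)butyl]-3-(2-methylprop-1-en-1-yl)tetrahydrofuran
Product: 15 (2S,3R)-5-methoxy-2-[(1R,2R)-1-(4-methoxybenzyloxy)-2-methyl-4-(phenylsulfonyl)butyl]-3-(2-methylprop-1-en-1-yl)tetrahydrofuran
Conditions: (NH4)6Mo7O24·4H2O (0.1 equiv), 30% H2O2, MeOH, 0 °C to rt
Reagents that add atoms: hydrogen peroxide, OO
Why: Molybdate-catalysed oxidation of sulfide to sulfone, which leaves unactivated olefins and the benzyl-type ether alone; methanol as solvent returns any exchanged acetal as the methyl acetal.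

Step 10
Reactants: 15 (2S,3R)-5-methoxy-2-[(1R,2R)-1-(4-methoxybenzyloxy)-2-methyl-4-(phenylsulfonyl)butyl]-3-(2-methylprop-1-en-1-yl)tetrahydrofuran
Product: 17 (2S,3S)-5-methoxy-2-[(1R,2R)-1-(4-methoxybenzyloxy)-2-methyl-4-(phenylsulfonyl)butyl]tetrahydrofuran-3-carbaldehyde, via C6 vicinal diol 16 (not isolated)
Conditions: OsO4 (2 mol%), NaIO4 (4 equiv), 2,6-lutidine, dioxane–H2O (3:1), rt; used crude
Reagents that add atoms: sodium periodate, [Na+].[O-]I(=O)(=O)=O (source of the aldehyde oxygen, relayed by catalytic OsO4)
Why: Lemieux–Johnson cleavage of the electron-rich trisubstituted olefin; osmium spares the 4-methoxybenzyl ether that ozone could attack, and lutidine suppresses over-oxidation. No stereocentre changes (the C7 descriptor changes only because of priorities).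

Step 11
Reactants: 18 prop-2-yn-1-ol
Product: 20 (Z)-3-iodo-2-methylprop-2-en-1-ol, via chelated (Z)-alkenylmagnesium alkoxide 19 (not isolated)
Conditions: MeMgBr (2.5 equiv), CuI (0.1 equiv), THF, −10 °C to rt; then I2, −10 °C
Reagents that add atoms: methylmagnesium bromide, C[Mg]Br; iodine, II
Why: Copper-catalysed anti carbomagnesiation of the propargylic alkoxide puts the methyl on C4 and magnesium on C5 in a five-membered chelate; iodinolysis with retention gives the (Z)-iodide, which fixes the C4=C5 geometry of the whole route.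

Step 12
Reactants: 20 (Z)-3-iodo-2-methylprop-2-en-1-ol
Product: 21 (Z)-triethyl[(3-iodo-2-methylprop-2-en-1-yl)oxy]silane
Conditions: TESCl, imidazole, CH2Cl2, 0 °C
Reagents that add atoms: chlorotriethylsilane, CC[Si](CC)(CC)Cl
Why: Silylation of a primary allylic alcohol; the triethylsilyl group is chosen because it can later be removed in the presence of a secondary tert-butyldimethylsilyl ether.

Step 13
Reactants: 17 (2S,3S)-5-methoxy-2-[(1R,2R)-1-(4-methoxybenzyloxy)-2-methyl-4-(phenylsulfonyl)butyl]tetrahydrofuran-3-carbaldehyde; 21 (Z)-triethyl[(3-iodo-2-methylprop-2-en-1-yl)oxy]silane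
Product: 22 (4Z,6S)-allylic alcohol of the open chain (C2 phenyl sulfone; 9-OPMB; C12 methyl acetal; 3-OTES)
Conditions: 21 (2 equiv), CrCl2 (6 equiv), NiCl2 (2 mol%), DMF (degassed), rt
Reagents that add atoms: none
Why: Nozaki–Hiyama–Kishi coupling; the alkenyl–chromium species (trivalent chromium) forms with retention of the (Z) geometry and adds only to the aldehyde, leaving sulfone and acetal untouched. In the Felkin–Anh transition state C8, the substituted ring carbon, is the large group and attack anti to it places O6 syn to C11 (6S); chromium is not expected to chelate the ring oxygen.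

Step 14
Reactants: 22 (4Z,6S)-allylic alcohol of the open chain
Product: 23 (4Z)-6-O-tert-butyldimethylsilyl-3-O-triethylsilyl bis-ether of the open chain
Conditions: TBSOTf, 2,6-lutidine, CH2Cl2, −78 °C
Reagents that add atoms: tert-butyldimethylsilyl trifluoromethanesulfonate, CC(C)(C)[Si](C)(C)OS(=O)(=O)C(F)(F)F
Why: Silyl triflate silylation of a hindered secondary allylic alcohol at low temperature, where the methyl acetal is not ionised; a silyl ether on O6 cannot act as an internal nucleophile towards C3.

Step 15
Reactants: 23 (4Z)-6-O-tert-butyldimethylsilyl-3-O-triethylsilyl bis-ether of the open chain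
Product: 24 (4Z)-C3 primary allylic alcohol with 6-OTBS
Conditions: PPTS (0.1 equiv), MeOH, 0 °C
Reagents that add atoms: none
Why: Mild acid methanolysis removes a primary triethylsilyl ether much faster than a hindered secondary tert-butyldimethylsilyl ether; the acetal stays a methyl acetal in methanol.

Step 16
Reactants: 24 (4Z)-C3 primary allylic alcohol with 6-OTBS
Product: 26 (4Z)-C3 allylic chloride with the C2 phenyl sulfone (6-OTBS; 9-OPMB; C12 methyl acetal), via C3 allylic mesylate 25 (not isolated)
Conditions: MsCl, 2,4,6-collidine, LiCl, DMF, 0 °C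
Reagents that add atoms: lithium chloride, [Li+].[Cl-]
Why: Mesylation followed by chloride displacement at the primary carbon; direct SN2 at C3 is favoured over attack at the hindered C5, so neither allylic transposition nor loss of the (Z) geometry is expected.

Step 17
Reactants: 26 (4Z)-C3 allylic chloride with the C2 phenyl sulfone (6-OTBS; 9-OPMB; C12 methyl acetal)
Product: 27 (4Z)-cyclodecene with 2-phenylsulfonyl (6-OTBS; 9-OPMB; trans-fused 12-methoxy-oxolane; both C2 epimers)
Conditions: KN(SiMe3)2 (2.5 equiv), THF, 0 °C to rt; 26 added over 8 h by syringe pump, final 0.002 M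
Reagents that add atoms: none
Why: The amide base deprotonates C2 next to the sulfone, the only carbon acid left because the lactone is an acetal and every hydroxyl is capped, and the carbanion displaces chloride from C3 in a direct SN2 reaction. The closest known reaction type is the intramolecular alkylation of sulfur-stabilised carbanions by allylic halides to ten-membered terpenoid rings. The one ring closed is the carbocycle, in the 10-exo-tet mode. No stereocentre of consequence is created: C2 forms as either epimer and loses its sulfonyl group in step 18, and C6–C10 are not α to any acidifying group. Ring closure must beat oligomerisation, which slow addition to high dilution and two turn elements should secure: the (Z)-olefin and the trans-fused oxolane that holds C6 and C9 as in 38. SN2 must beat SN2′, which is expected because C3 is primary and open whereas C5 is secondary, flanked by the silyloxy carbon, and would give an eight-membered ring. The hindered base should not alkylate on nitrogen, the (Z) geometry survives because no allyl–metal intermediate forms, and O6 as a silyl ether cannot close a dihydrofuran onto C3.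

Step 18
Reactants: 27 (4Z)-cyclodecene with 2-phenylsulfonyl
Product: 28 (4Z)-cyclodecene with 6-OTBS; 9-OPMB; trans-fused 12-methoxy-oxolane
Conditions: Mg turnings (20 equiv), MeOH, 50 °C
Reagents that add atoms: none
Why: Reductive desulfonylation by electron transfer from magnesium; C2 becomes a methylene group and both epimers converge. Silyl ether, benzyl-type ether, acetal and isolated olefin are inert to these conditions.

Step 19
Reactants: 28 (4Z)-cyclodecene with 6-OTBS; 9-OPMB; trans-fused 12-methoxy-oxolane
Product: 29 (4Z)-cyclodecene-fused lactol (12-hydroxy-oxolane; 6-OTBS; 9-OPMB)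
Conditions: AcOH–THF–H2O (3:1:1), 40 °C
Reagents that add atoms: water, O
Why: Hydrolysis of a 2-alkoxytetrahydrofuran, an acetal as labile as a tetrahydropyranyl ether, under conditions a hindered secondary tert-butyldimethylsilyl ether tolerates.

Step 20
Reactants: 29 (4Z)-cyclodecene-fused lactol
Product: 30 (4Z)-12,8-lactone (6-OTBS; 9-OPMB)
Conditions: Pr4N[RuO4] (5 mol%), NMO, 4 Å molecular sieves, CH2Cl2, rt
Reagents that add atoms: none
Why: Ley–Griffith oxidation of a lactol to the lactone; because O8 was never free apart from C12, only the γ-lactone can form.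

Step 21
Reactants: 30 (4Z)-12,8-lactone (6-OTBS; 9-OPMB)
Product: 33 (4Z)-α-methylene-12,8-lactone (6-OTBS; 9-OPMB), via 11-(dimethylaminomethyl) lactone 31 (not isolated), via its trimethylammonium iodide 32 (not isolated)
Conditions: LiN(iPr)2 (1.3 equiv), THF, −78 °C; Me2N=CH2+ I−, −78 °C to rt; then MeI, MeOH, rt; then aq NaHCO3, EtOAc, rt
Reagents that add atoms: N,N-dimethylmethyleneiminium iodide (Eschenmoser's salt), C[N+](C)=C.[I-]
Why: Mannich reaction of the lactone enolate, quaternisation and mild Hofmann-type elimination; only C11 is enolisable and no leaving group sits β to the enolate, and the configuration at C11 is lost in the elimination.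

Step 22
Reactants: 33 (4Z)-α-methylene-12,8-lactone (6-OTBS; 9-OPMB)
Product: 34 (4Z)-6-hydroxy-α-methylene-12,8-lactone (9-OPMB)
Conditions: HF·pyridine, pyridine, THF, 0 °C to rt
Reagents that add atoms: none
Why: Buffered fluoride desilylation; the weakly acidic medium avoids conjugate addition to the methylene lactone and base-induced shift of the lactone from O8 to O6.

Step 23
Reactants: 34 (4Z)-6-hydroxy-α-methylene-12,8-lactone (9-OPMB)
Product: 35 (4R,5S)-4,5-epoxy-6-hydroxy-α-methylene-12,8-lactone (9-OPMB)
Conditions: mCPBA, NaHCO3, CH2Cl2, 0 °C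
Reagents that add atoms: 3-chloroperoxybenzoic acid, O=C(OO)c1cccc(Cl)c1
Why: Peracid epoxidation of the electron-rich trisubstituted olefin; the conjugated exo-methylene is inert. With H6 eclipsing the olefin (allylic 1,3-strain against C3), O6 lies on the outer face at about 120° to the π plane, the geometry preferred for hydrogen-bonded peracid delivery, so peripheral attack and hydroxyl direction both give the epoxide threo to O6. A vanadium-alkoxide delivery, which prefers a dihedral of 40–50°, is less safe in a medium-ring (Z)-cycloalkenol.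

Step 24
Reactants: 35 (4R,5S)-4,5-epoxy-6-hydroxy-α-methylene-12,8-lactone (9-OPMB); 36 3-methylbut-2-enoic acid
Product: 37 (4R,5S)-4,5-epoxy-6-(3-methylbut-2-enoyloxy)-α-methylene-12,8-lactone (9-OPMB)
Conditions: DCC, DMAP, CH2Cl2, 0 °C to rt
Reagents that add atoms: none
Why: Steglich esterification; with no stoichiometric amine base present, formation of the vinylketene that would deconjugate the senecioate is suppressed, and epoxide and methylene lactone are untouched.

Step 25
Reactants: 37 (4R,5S)-4,5-epoxy-6-(3-methylbut-2-enoyloxy)-α-methylene-12,8-lactone (9-OPMB)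
Product: 38 (4R,5S,6R,7S,8S,9R,10R)-4,5-epoxy-9-hydroxy-6-(3-methylbut-2-enoyloxy)germacr-11(13)-en-12,8-olide (CNP0119422.2)
Conditions: DDQ, CH2Cl2–pH 7 phosphate buffer (10:1), 0 °C to rt
Reagents that add atoms: none
Why: Oxidative cleavage of the 4-methoxybenzyl ether by hydride abstraction and hydrolysis; the buffered, near-neutral conditions spare epoxide, senecioate and methylene lactone.

## Compound list

1 | (S)-5-(hydroxymethyl)furan-2(5H)-one | O=C1C=C[C@@H](CO)O1 | starting material
2 | (S)-5-[(tert-butyldimethylsilyloxy)methyl]furan-2(5H)-one | O=C1C=C[C@@H](CO[Si](C)(C)C(C)(C)C)O1 | intermediate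
3 | (2-methylprop-1-en-1-yl)magnesium bromide | CC(C)=C[Mg]Br | starting material
4 | bromomagnesium bis(2-methylprop-1-en-1-yl)cuprate | CC(C)=C[Cu-]C=C(C)C.[Mg+]Br | intermediate (not isolated)
5 | (4R,5S)-5-[(tert-butyldimethylsilyloxy)methyl]-4-(2-methylprop-1-en-1-yl)dihydrofuran-2(3H)-one | O=C1C[C@H](C=C(C)C)[C@@H](CO[Si](C)(C)C(C)(C)C)O1 | intermediate
6 | (4R,5S)-5-[(tert-butyldimethylsilyloxy)methyl]-4-(2-methylprop-1-en-1-yl)tetrahydrofuran-2-ol, both C2 epimers | OC1C[C@H](C=C(C)C)[C@@H](CO[Si](C)(C)C(C)(C)C)O1 | intermediate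
7 | [(2S,3R)-5-methoxy-3-(2-methylprop-1-en-1-yl)tetrahydrofuran-2-yl]methanol, both C5 epimers | COC1C[C@H](C=C(C)C)[C@@H](CO)O1 | intermediate
8 | (2S,3R)-5-methoxy-3-(2-methylprop-1-en-1-yl)tetrahydrofuran-2-carbaldehyde | COC1C[C@H](C=C(C)C)[C@@H](C=O)O1 | intermediate
9 | (E)-but-2-ene | C/C=C/C | starting material
10 | [(E)-but-2-en-1-yl]bis(isopinocampheyl)borane of the (−)-α-pinene series | C/C=C/CB([C@H]1C[C@H]2C[C@@H]([C@@H]1C)C2(C)C)[C@H]1C[C@H]2C[C@@H]([C@@H]1C)C2(C)C | intermediate (not isolated)
11 | (1R,2R)-1-[(2S,3R)-5-methoxy-3-(2-methylprop-1-en-1-yl)tetrahydrofuran-2-yl]-2-methylbut-3-en-1-ol | C=C[C@@H](C)[C@@H](O)[C@H]1OC(OC)C[C@@H]1C=C(C)C | intermediate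
12 | (2S,3R)-5-methoxy-2-[(1R,2R)-1-(4-methoxybenzyloxy)-2-methylbut-3-en-1-yl]-3-(2-methylprop-1-en-1-yl)tetrahydrofuran | C=C[C@@H](C)[C@@H](OCc1ccc(OC)cc1)[C@H]2OC(OC)C[C@@H]2C=C(C)C | intermediate
13 | benzenethiol | Sc1ccccc1 | starting material
14 | (2S,3R)-5-methoxy-2-[(1R,2R)-1-(4-methoxybenzyloxy)-2-methyl-4-(phenylsulfanyl)butyl]-3-(2-methylprop-1-en-1-yl)tetrahydrofuran | c1ccccc1SCC[C@@H](C)[C@@H](OCc1ccc(OC)cc1)[C@H]2OC(OC)C[C@@H]2C=C(C)C | intermediate
15 | (2S,3R)-5-methoxy-2-[(1R,2R)-1-(4-methoxybenzyloxy)-2-methyl-4-(phenylsulfonyl)butyl]-3-(2-methylprop-1-en-1-yl)tetrahydrofuran | O=S(=O)(c1ccccc1)CC[C@@H](C)[C@@H](OCc1ccc(OC)cc1)[C@H]2OC(OC)C[C@@H]2C=C(C)C | intermediate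
16 | 1-{(2S,3R)-5-methoxy-2-[(1R,2R)-1-(4-methoxybenzyloxy)-2-methyl-4-(phenylsulfonyl)butyl]tetrahydrofuran-3-yl}-2-methylpropane-1,2-diol, both C1 epimers | O=S(=O)(c1ccccc1)CC[C@@H](C)[C@@H](OCc1ccc(OC)cc1)[C@H]2OC(OC)C[C@@H]2C(O)C(C)(C)O | intermediate (not isolated)
17 | (2S,3S)-5-methoxy-2-[(1R,2R)-1-(4-methoxybenzyloxy)-2-methyl-4-(phenylsulfonyl)butyl]tetrahydrofuran-3-carbaldehyde | O=S(=O)(c1ccccc1)CC[C@@H](C)[C@@H](OCc1ccc(OC)cc1)[C@H]2OC(OC)C[C@@H]2C=O | intermediate
18 | prop-2-yn-1-ol | C#CCO | starting material
19 | bromomagnesium (Z)-3-(bromomagnesio)-2-methylprop-2-en-1-olate | Br[Mg]OC/C(C)=C\[Mg]Br | intermediate (not isolated)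
20 | (Z)-3-iodo-2-methylprop-2-en-1-ol | OC/C(C)=C\I | intermediate
21 | (Z)-triethyl[(3-iodo-2-methylprop-2-en-1-yl)oxy]silane | CC[Si](CC)(CC)OC/C(C)=C\I | intermediate
22 | open chain PhSO2–C2H2–C1H2–C10H(CH3)–C9H(OPMB)–C8H(–O–C12H(OCH3)–C11H2–)C7H–C6H(OH)–C5H=C4(CH3)–C3H2–OTES with the oxolane closed between C8 and C7; (4Z), (6S,7R,8S,9R,10R) | O=S(=O)(c1ccccc1)CC[C@@H](C)[C@@H](OCc1ccc(OC)cc1)[C@H]2OC(OC)C[C@@H]2[C@@H](O)/C=C(C)\CO[Si](CC)(CC)CC | intermediate
23 | 6-O-tert-butyldimethylsilyl ether of 22; (4Z), (6S,7S,8S,9R,10R) | O=S(=O)(c1ccccc1)CC[C@@H](C)[C@@H](OCc1ccc(OC)cc1)[C@H]2OC(OC)C[C@@H]2[C@@H](O[Si](C)(C)C(C)(C)C)/C=C(C)\CO[Si](CC)(CC)CC | intermediate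
24 | C3 primary allylic alcohol from 23 (6-OTBS kept); (4Z), (6S,7S,8S,9R,10R) | O=S(=O)(c1ccccc1)CC[C@@H](C)[C@@H](OCc1ccc(OC)cc1)[C@H]2OC(OC)C[C@@H]2[C@@H](O[Si](C)(C)C(C)(C)C)/C=C(C)\CO | intermediate
25 | C3 methanesulfonate of 24 | O=S(=O)(c1ccccc1)CC[C@@H](C)[C@@H](OCc1ccc(OC)cc1)[C@H]2OC(OC)C[C@@H]2[C@@H](O[Si](C)(C)C(C)(C)C)/C=C(C)\COS(C)(=O)=O | intermediate (not isolated)
26 | open-chain C2 phenyl sulfone with (Z)-allylic chloride at C3, 6-OTBS, 9-OPMB, C12 methyl acetal (oxolane O8–C12–C11–C7–C8); (6S,7S,8S,9R,10R) | O=S(=O)(c1ccccc1)CC[C@@H](C)[C@@H](OCc1ccc(OC)cc1)[C@H]2OC(OC)C[C@@H]2[C@@H](O[Si](C)(C)C(C)(C)C)/C=C(C)\CCl | intermediate (key-step precursor)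
27 | (4Z)-cyclodec-4-ene C1–C10 with phenylsulfonyl on C2 (both epimers), 6-OTBS, 9-OPMB, 10-methyl, 4-methyl and the 12-methoxy-oxolane trans-fused at C7–C8; (6S,7S,8S,9R,10R) | O=S(=O)(c1ccccc1)C3C[C@@H](C)[C@@H](OCc1ccc(OC)cc1)[C@H]2OC(OC)C[C@@H]2[C@@H](O[Si](C)(C)C(C)(C)C)/C=C(C)\C3 | intermediate (key-step product)
28 | desulfonylated (4Z)-cyclodecene, otherwise as 27; (6S,7S,8S,9R,10R) | C1C[C@@H](C)[C@@H](OCc3ccc(OC)cc3)[C@H]2OC(OC)C[C@@H]2[C@@H](O[Si](C)(C)C(C)(C)C)/C=C(C)\C1 | intermediate
29 | lactol of 28 (12-hydroxy-oxolane); (6S,7S,8S,9R,10R) | C1C[C@@H](C)[C@@H](OCc3ccc(OC)cc3)[C@H]2OC(O)C[C@@H]2[C@@H](O[Si](C)(C)C(C)(C)C)/C=C(C)\C1 | intermediate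
30 | (4Z)-6-OTBS-9-OPMB-germacr-4-en-12,8-olide lacking C13; (6S,7S,8S,9R,10R) | C1C[C@@H](C)[C@@H](OCc3ccc(OC)cc3)[C@H]2OC(=O)C[C@@H]2[C@@H](O[Si](C)(C)C(C)(C)C)/C=C(C)\C1 | intermediate
31 | 11-(dimethylaminomethyl) derivative of 30 (C11 epimers) | C1C[C@@H](C)[C@@H](OCc3ccc(OC)cc3)[C@H]2OC(=O)C(CN(C)C)[C@@H]2[C@@H](O[Si](C)(C)C(C)(C)C)/C=C(C)\C1 | intermediate (not isolated)
32 | trimethylammonium iodide of 31 | C1C[C@@H](C)[C@@H](OCc3ccc(OC)cc3)[C@H]2OC(=O)C(C[N+](C)(C)C)[C@@H]2[C@@H](O[Si](C)(C)C(C)(C)C)/C=C(C)\C1.[I-] | intermediate (not isolated)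
33 | (4Z)-6-OTBS-9-OPMB-germacra-4,11(13)-dien-12,8-olide; (6S,7S,8S,9R,10R) | C1C[C@@H](C)[C@@H](OCc3ccc(OC)cc3)[C@H]2OC(=O)C(=C)[C@@H]2[C@@H](O[Si](C)(C)C(C)(C)C)/C=C(C)\C1 | intermediate
34 | (4Z)-6-hydroxy-9-OPMB-germacra-4,11(13)-dien-12,8-olide; (6S,7R,8S,9R,10R) | C1C[C@@H](C)[C@@H](OCc3ccc(OC)cc3)[C@H]2OC(=O)C(=C)[C@@H]2[C@@H](O)/C=C(C)\C1 | intermediate
35 | (4R,5S,6R,7R,8S,9R,10R)-4,5-epoxy-6-hydroxy-9-(4-methoxybenzyloxy)germacr-11(13)-en-12,8-olide | C1C[C@@H](C)[C@@H](OCc3ccc(OC)cc3)[C@H]2OC(=O)C(=C)[C@@H]2[C@@H](O)[C@@H]4O[C@]4(C)C1 | intermediate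
36 | 3-methylbut-2-enoic acid | CC(C)=CC(=O)O | starting material
37 | (4R,5S,6R,7S,8S,9R,10R)-4,5-epoxy-9-(4-methoxybenzyloxy)-6-(3-methylbut-2-enoyloxy)germacr-11(13)-en-12,8-olide | C1C[C@@H](C)[C@@H](OCc3ccc(OC)cc3)[C@H]2OC(=O)C(=C)[C@@H]2[C@@H](OC(=O)C=C(C)C)[C@@H]4O[C@]4(C)C1 | intermediate
38 | (4R,5S,6R,7S,8S,9R,10R)-4,5-epoxy-9-hydroxy-6-(3-methylbut-2-enoyloxy)germacr-11(13)-en-12,8-olide (CNP0119422.2) | C=C1C(=O)O[C@@H]2[C@H](O)[C@H](C)CCC[C@@]3(C)O[C@H]3[C@H](OC(=O)C=C(C)C)[C@@H]12 | target

## Step count and least certain steps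

Total step count: 25. Longest linear sequence: 23 steps (1 to 38 through steps 1–10 and 13–25); the side branch 18 to 21 takes 2 steps.

**Step 17 (key step).** Intermolecular alkylation can outrun the closure of a strained ten-membered ring. The amide base may also consume the allylic chloride by elimination or N-alkylation, and closure through C5 (SN2′) would give an eight-membered ring. The fallback uses a doubly stabilised, far less basic carbanion under carbonate conditions. It sets out from 23. The sulfone is deprotonated with LiN(iPr)2 (2.2 equiv) and sulfonylated with benzenesulfonyl fluoride to the geminal bis(phenylsulfonyl) bis-silyl ether F1. PPTS in methanol gives the geminal bis-sulfone allylic alcohol F2. MsCl, LiCl and collidine give the geminal bis-sulfone allylic chloride F3. Cs2CO3 and CsI in MeCN at high dilution (Finkelstein activation in the flask) close the ring to the 2,2-bis(phenylsulfonyl) cyclodecene F4. Magnesium in methanol removes both sulfonyl groups, and the route is rejoined at 28.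

**Step 13.** The facial bias at C6 may be low, or coordination of chromium to the ring oxygen O8 may compete with the Felkin–Anh mode. The β-alkoxy aldehyde may also epimerise or open by β-elimination if handled slowly. The fallback sets C6 by reagent control. It sets out from 22 as its C6 epimer mixture. Dess–Martin oxidation gives the (Z)-enone F5, which is reduced with (S)-2-methyl-CBS-oxazaborolidine and catecholborane in toluene at −78 °C (Corey–Bakshi–Shibata reduction, the conjugated alkenyl arm taken as the large substituent). This returns a single epimer of 22.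

**Step 23.** Facial selectivity may be poor if a ring conformer with O6 turned inwards reacts, because hydrogen-bonded delivery would then reach the other face. The fallback relies on steric control alone. It sets out from 33, where the bulky silyl ether should hold H6 inside. Dimethyldioxirane in acetone at 0 °C gives the 4,5-epoxy silyl ether F6 by peripheral attack. HF·pyridine then frees O6 and the route is rejoined at 35.

**Step 8.** The reversible thiyl addition may stall, or net addition to the trisubstituted olefin may erode chemoselectivity. The fallback is ionic and sets out from 12. 9-BBN followed by NaOH and H2O2 hydroborates only the terminal olefin to the C2 primary alcohol F7. Diphenyl disulfide and tributylphosphine convert it into the sulfide, and the route is rejoined at 14.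

## Further compounds

F1 | step 17 | geminal bis(phenylsulfonyl) analogue of 23 (second PhSO2 on C2) | O=S(=O)(c1ccccc1)C(S(=O)(=O)c1ccccc1)C[C@@H](C)[C@@H](OCc1ccc(OC)cc1)[C@H]2OC(OC)C[C@@H]2[C@@H](O[Si](C)(C)C(C)(C)C)/C=C(C)\CO[Si](CC)(CC)CC
F2 | step 17 | geminal bis-sulfone C3 allylic alcohol | O=S(=O)(c1ccccc1)C(S(=O)(=O)c1ccccc1)C[C@@H](C)[C@@H](OCc1ccc(OC)cc1)[C@H]2OC(OC)C[C@@H]2[C@@H](O[Si](C)(C)C(C)(C)C)/C=C(C)\CO
F3 | step 17 | geminal bis-sulfone C3 allylic chloride | O=S(=O)(c1ccccc1)C(S(=O)(=O)c1ccccc1)C[C@@H](C)[C@@H](OCc1ccc(OC)cc1)[C@H]2OC(OC)C[C@@H]2[C@@H](O[Si](C)(C)C(C)(C)C)/C=C(C)\CCl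
F4 | step 17 | 2,2-bis(phenylsulfonyl) analogue of 27 | O=S(=O)(c1ccccc1)C3(S(=O)(=O)c1ccccc1)C[C@@H](C)[C@@H](OCc1ccc(OC)cc1)[C@H]2OC(OC)C[C@@H]2[C@@H](O[Si](C)(C)C(C)(C)C)/C=C(C)\C3
F5 | step 13 | (Z)-enone, C6 ketone of 22 | O=S(=O)(c1ccccc1)CC[C@@H](C)[C@@H](OCc1ccc(OC)cc1)[C@H]2OC(OC)C[C@@H]2C(=O)/C=C(C)\CO[Si](CC)(CC)CC
F6 | step 23 | (4R,5S)-4,5-epoxide of 33 (6-OTBS kept) | C1C[C@@H](C)[C@@H](OCc3ccc(OC)cc3)[C@H]2OC(=O)C(=C)[C@@H]2[C@@H](O[Si](C)(C)C(C)(C)C)[C@@H]4O[C@]4(C)C1
F7 | step 8 | C2 primary alcohol from 12: (3R,4R)-4-(4-methoxybenzyloxy)-4-[(2S,3R)-5-methoxy-3-(2-methylprop-1-en-1-yl)tetrahydrofuran-2-yl]-3-methylbutan-1-ol | OCC[C@@H](C)[C@@H](OCc1ccc(OC)cc1)[C@H]2OC(OC)C[C@@H]2C=C(C)C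
A1 | alternative 1 | trans-lactone with the (1R,2R)-1-(tert-butyldimethylsilyloxy)-2-methylpent-4-enyl chain on C8 and the (1R,2Z)-3-iodo-1-(triethylsilyloxy)but-2-enyl chain on C7 | C=CC[C@@H](C)[C@@H](O[Si](C)(C)C(C)(C)C)[C@H]1OC(=O)C[C@@H]1[C@@H](O[Si](CC)(CC)CC)/C=C(C)\I
A2 | alternative 1 | lactone-fused (Z)-cyclodecene with 6-OTES, 9-OTBS and C11 as methylene | C1C(=O)O[C@@H]2[C@H](O[Si](C)(C)C(C)(C)C)[C@H](C)CCC/C(C)=C\[C@H](O[Si](CC)(CC)CC)[C@@H]12
A3 | alternative 2 | cis-decalin with C9 tertiary hydroxyl, angular C4 methyl, equatorial C5 mesylate, 6-OTES, 7-vinyl, 8-OPMB and 10-methyl | C=C[C@H]1[C@H](OCc2ccc(OC)cc2)[C@@]3(O)[C@H](C)CCC[C@@]3(C)[C@@H](OS(C)(=O)=O)[C@@H]1O[Si](CC)(CC)CC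
A4 | alternative 2 | (Z)-cyclodec-5-enone (C9 ketone) with 6-OTES, 7-vinyl, 8-OPMB and 10-methyl | O=C1[C@H](C)CCC/C(C)=C\[C@H](O[Si](CC)(CC)CC)[C@@H](C=C)[C@@H]1OCc2ccc(OC)cc2
A5 | alternative 3 | trans-1-[(E)-prop-1-enyl]-2-vinylcyclohexanol carrying the C4–C5 epoxide, 6-OTBS and the 2-(4-methoxybenzyloxy)ethyl chain on C7 | C/C=C/[C@]1(O)[C@@H](C=C)[C@@]2(C)O[C@H]2[C@H](O[Si](C)(C)C(C)(C)C)[C@H]1CCOCc3ccc(OC)cc3
A6 | alternative 3 | ten-membered C8 ketone with (E)-C2=C3 olefin, C4–C5 epoxide, 6-OTBS, 10-methyl and the 2-(4-methoxybenzyloxy)ethyl chain on C7 | O=C1C[C@H](C)C/C=C/[C@@]2(C)O[C@H]2[C@H](O[Si](C)(C)C(C)(C)C)[C@H]1CCOCc3ccc(OC)cc3
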